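## Retrosynthetic overview
1. The target comes from a bromochloro-dihydropyranone. Its C-3 carbinol is made by 1,2-reduction followed by SN2 inversion.
2. That pyranone comes from a 2,2,6,6-tetrasubstituted dihydropyranone carrying a 4-methylcyclohex-3-enyl group. C–Br and C–Cl are added by a face-inverting, selenium-relayed bromochlorination.
3. The gem-dimethyl carbon comes from a pyranone hemiketal (C–CH3 for C–OH). The hemiketal comes from a tertiary 5-methylfuryl carbinol by oxidative furan-to-pyranone ring expansion, which is the key step.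
4. The carbinol comes from (S)-4-acetyl-1-methylcyclohexene and 2-methylfuran by reagent-controlled 1,2-addition. The ketone comes from isoprene and methyl vinyl ketone by a catalytic asymmetric [4+2].
5. Ring order: ring A (carbocycle) is made first, the furan is then attached, and ring B (pyran) is made by expanding the furan.

Assumption: the antipodes named for the catalyst of step 1 and the ligand of step 2 follow the sense of induction of the closest known cases. Both antipodes are available, and the sense is checked on 3 (known rotation) and on 7.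

## Route

Step 1
Reactants: 1 isoprene; 2 methyl vinyl ketone
Product: 3 (S)-1-(4-methylcyclohex-3-en-1-yl)ethan-1-one
Conditions: (R)-3,3-diphenyl-1-(o-tolyl)tetrahydropyrrolo[1,2-c][1,3,2]oxazaborole·HNTf2 (10 mol %), CH2Cl2, −40 °C
Reagents that add atoms: none
Why: Catalytic asymmetric Diels–Alder reaction in which the cationic oxazaborolidine binds the enone carbonyl, blocks one face of the dienophile and sharpens the para orientation of isoprene, which sets the only stereocentre (C-1 of ring A) as S.

Step 2
Reactants: 3 (S)-1-(4-methylcyclohex-3-en-1-yl)ethan-1-one; 4 2-methylfuran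
Product: 7 (1R)-1-[(1S)-4-methylcyclohex-3-en-1-yl]-1-(5-methylfuran-2-yl)ethan-1-ol, via 5-methyl-2-furyllithium 5 (not isolated), via 5-methyl-2-furylmagnesium bromide 6 (not isolated)
Conditions: 4, n-BuLi, Et2O, 0 °C → rt; MgBr2·OEt2; (R,R)-1,2-diaminocyclohexane-derived N,N,O aminophenol ligand (1.1 equiv), toluene, −78 °C; then 3; aqueous work-up
Reagents that add atoms: none
Why: Ligand-mediated asymmetric Grignard 1,2-addition to a methyl ketone, in which the chiral magnesium aminophenolate tells CH3 from the branched ring carbon and delivers the furyl group to the Si face, so the carbinol carbon is set as R by reagent control because the resident centre (which differs only in a remote alkene) gives no bias of its own.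

Step 3
Reactants: 7 (1R)-1-[(1S)-4-methylcyclohex-3-en-1-yl]-1-(5-methylfuran-2-yl)ethan-1-ol
Product: 9 (2R)-6-hydroxy-2,6-dimethyl-2-[(1S)-4-methylcyclohex-3-en-1-yl]-2H-pyran-3(6H)-one (both anomers), via Z-enedione 8 (not isolated)
Conditions: NBS (1.0 equiv), NaHCO3, THF–H2O (4:1), 0 °C
Reagents that add atoms: water, O
Why: Achmatowicz oxidative ring expansion, in which Br+ attacks the electron-rich 2,5-dialkylfuran much faster than the isolated trisubstituted alkene, water opens the ring to Z-enedione 8 and the tertiary hydroxyl closes on the methyl ketone, so the five-membered furan becomes the six-membered pyranone with the carbinol centre untouched (the hemiketal carbon is a mixture that is erased in step 4).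

Step 4
Reactants: 9 (2R)-6-hydroxy-2,6-dimethyl-2-[(1S)-4-methylcyclohex-3-en-1-yl]-2H-pyran-3(6H)-one
Product: 10 (2R)-2,6,6-trimethyl-2-[(1S)-4-methylcyclohex-3-en-1-yl]-2H-pyran-3(6H)-one
Conditions: AlMe3 (3.5 equiv), CH2Cl2, −78 → −10 °C
Reagents that add atoms: trimethylaluminium, C[Al](C)C
Why: Oxocarbenium substitution of the C-glycosidation type, in which AlMe3 deprotonates and ionises the hemiketal and transfers methyl to the cyclic oxocarbenium carbon, which becomes a gem-dimethyl carbon (no new stereocentre), while the ketone, flanked by a fully substituted carbon, does not add AlMe3 at low temperature.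

Step 5
Reactants: 10 (2R)-2,6,6-trimethyl-2-[(1S)-4-methylcyclohex-3-en-1-yl]-2H-pyran-3(6H)-one
Product: 13 (2R)-2-[(1S,3S,4S)-3-bromo-4-chloro-4-methylcyclohexyl]-2,6,6-trimethyl-2H-pyran-3(6H)-one, via bromo selenide 11 (not isolated), via selenium dichloride 12 (not isolated)
Conditions: PhSeBr (1.05 equiv), CH2Cl2, −78 → −30 °C, 1 h; then SO2Cl2 (1.05 equiv), −78 → 0 °C, dark
Reagents that add atoms: benzeneselenenyl bromide, Br[Se]c1ccccc1; sulfuryl chloride, O=S(=O)(Cl)Cl
Why: Proposed new method: a selenium-relayed bromochlorination that inverts the facial outcome of direct BrCl addition; reversible PhSeBr addition funnels both alkene faces into the trans-diaxial Markovnikov adduct 11 (PhSe axial on C-3 and trans to the equatorial pyranone substituent, Br axial on tertiary C-4); SO2Cl2 raises selenium to the tetravalent dichloride 12, whose C–Se bond is expelled by the antiperiplanar bromine (a 1,2-bromine shift through a bromiranium ion on the face cis to the C-1 substituent); the chloride released on the opposite face collapses on the tertiary carbon, so Br ends equatorial on C-3 (S) and Cl equatorial on C-4 (S), the arrangement that direct bromonium/chloride addition under the trans-diaxial rule does not give; the closest known reactions are the two-stage selenium-mediated syn-dichlorination of alkenes (anti chloroselenation, oxidation, invertive displacement of selenium) and neighbouring-bromine participation in the solvolysis of trans-2-bromocycloalkyl sulfonates.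

Step 6
Reactants: 13 (2R)-2-[(1S,3S,4S)-3-bromo-4-chloro-4-methylcyclohexyl]-2,6,6-trimethyl-2H-pyran-3(6H)-one
Product: 14 (2R,3S)-2-[(1S,3S,4S)-3-bromo-4-chloro-4-methylcyclohexyl]-2,6,6-trimethyl-3,6-dihydro-2H-pyran-3-ol
Conditions: NaBH4, CeCl3·7H2O, MeOH, −78 °C
Reagents that add atoms: none
Why: Luche 1,2-reduction, where in the envelope of ring B the ring A substituent is pseudo-equatorial and the 2-methyl pseudo-axial, so hydride enters anti to that methyl and gives the pseudo-equatorial (3S)-alcohol (OH cis to 2-CH3) with the halides untouched.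

Step 7
Reactants: 14 (2R,3S)-2-[(1S,3S,4S)-3-bromo-4-chloro-4-methylcyclohexyl]-2,6,6-trimethyl-3,6-dihydro-2H-pyran-3-ol
Product: 16 (2R,3R)-2-[(1S,3S,4S)-3-bromo-4-chloro-4-methylcyclohexyl]-2,6,6-trimethyl-3,6-dihydro-2H-pyran-3-ol, via 4-nitrobenzoate 15 (not isolated)
Conditions: 4-O2NC6H4CO2H, PPh3, DIAD, THF, 0 °C → rt; then K2CO3, MeOH, rt
Reagents that add atoms: 4-nitrobenzoic acid, O=C(O)c1ccc(cc1)[N+](=O)[O-]
Why: Mitsunobu inversion followed by transesterification, in which the activated allylic C–O bond is displaced by 4-nitrobenzoate in an SN2 sense from the open face anti to the pseudo-axial 2-methyl, which turns C-3 into R, and mild methanolysis frees the alcohol without touching the equatorial bromide and chloride.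

## Compound list
1 | isoprene | C=CC(C)=C | starting material
2 | methyl vinyl ketone | CC(=O)C=C | starting material
3 | (S)-1-(4-methylcyclohex-3-en-1-yl)ethan-1-one | CC(=O)[C@H]1CCC(C)=CC1 | intermediate
4 | 2-methylfuran | Cc1ccco1 | starting material
5 | (5-methylfuran-2-yl)lithium | [Li]c1ccc(C)o1 | intermediate
6 | bromo(5-methylfuran-2-yl)magnesium | Br[Mg]c1ccc(C)o1 | intermediate
7 | (1R)-1-[(1S)-4-methylcyclohex-3-en-1-yl]-1-(5-methylfuran-2-yl)ethan-1-ol | Cc1ccc(o1)[C@@](C)([C@H]2CCC(C)=CC2)O | intermediate
8 | (3Z,6R)-6-hydroxy-6-[(1S)-4-methylcyclohex-3-en-1-yl]hept-3-ene-2,5-dione | CC(=O)/C=C\C(=O)[C@@](C)([C@H]1CCC(C)=CC1)O | intermediate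
9 | (2R)-6-hydroxy-2,6-dimethyl-2-[(1S)-4-methylcyclohex-3-en-1-yl]-2H-pyran-3(6H)-one, both anomers at C-6 | CC1(O)C=CC(=O)[C@@](C)([C@H]2CCC(C)=CC2)O1 | intermediate
10 | (2R)-2,6,6-trimethyl-2-[(1S)-4-methylcyclohex-3-en-1-yl]-2H-pyran-3(6H)-one | CC1(C)C=CC(=O)[C@@](C)([C@H]2CCC(C)=CC2)O1 | intermediate
11 | (2R)-2-[(1S,3R,4R)-4-bromo-4-methyl-3-(phenylselanyl)cyclohexyl]-2,6,6-trimethyl-2H-pyran-3(6H)-one | CC1(C)C=CC(=O)[C@@](C)([C@H]2CC[C@@](C)(Br)[C@H]([Se]c3ccccc3)C2)O1 | intermediate
12 | (2R)-2-{(1S,3R,4R)-4-bromo-3-[dichloro(phenyl)-λ4-selanyl]-4-methylcyclohexyl}-2,6,6-trimethyl-2H-pyran-3(6H)-one | CC1(C)C=CC(=O)[C@@](C)([C@H]2CC[C@@](C)(Br)[C@H]([Se](Cl)(Cl)c3ccccc3)C2)O1 | intermediate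
13 | (2R)-2-[(1S,3S,4S)-3-bromo-4-chloro-4-methylcyclohexyl]-2,6,6-trimethyl-2H-pyran-3(6H)-one | CC1(C)C=CC(=O)[C@@](C)([C@H]2CC[C@](C)(Cl)[C@@H](Br)C2)O1 | intermediate
14 | (2R,3S)-2-[(1S,3S,4S)-3-bromo-4-chloro-4-methylcyclohexyl]-2,6,6-trimethyl-3,6-dihydro-2H-pyran-3-ol | CC1(C)C=C[C@H](O)[C@@](C)([C@H]2CC[C@](C)(Cl)[C@@H](Br)C2)O1 | intermediate
15 | (2R,3R)-2-[(1S,3S,4S)-3-bromo-4-chloro-4-methylcyclohexyl]-2,6,6-trimethyl-3,6-dihydro-2H-pyran-3-yl 4-nitrobenzoate | CC1(C)C=C[C@@H](OC(=O)c3ccc(cc3)[N+](=O)[O-])[C@@](C)([C@H]2CC[C@](C)(Cl)[C@@H](Br)C2)O1 | intermediate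
16 | (2R,3R)-2-[(1S,3S,4S)-3-bromo-4-chloro-4-methylcyclohexyl]-2,6,6-trimethyl-3,6-dihydro-2H-pyran-3-ol | CC1(C)C=C[C@@H](O)[C@@](C)([C@H]2CC[C@](C)(Cl)[C@@H](Br)C2)O1 | target

## Step count and risks
Total steps: 7. Longest linear sequence: 7 (from 1 and 2 to 16; 4 enters at step 2).

**Step 5 (the proposed new step).**
- Risk: bromide and chloride may scramble at selenium before the C–Se bond breaks, which gives the syn bromochloride.
- Risk: chloride may attack the secondary carbon of the bromiranium ion, which gives the regioisomer.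
- Risk: the bromiranium ion may lose Br+, and re-addition then gives the trans-diaxial diastereomer.
- The fallback uses known reactions only. It sets out from 10 and comes back at 13.
- The ring A alkene of 10 is epoxidised with mCPBA/NaHCO3 (CH2Cl2, 0 °C; the enone alkene is inert). The two epoxides are separated on silica.
- The epoxide kept has oxygen trans to the pyranone substituent. It is (2R)-2,6,6-trimethyl-2-[(1R,3S,6S)-6-methyl-7-oxabicyclo[4.1.0]heptan-3-yl]-2H-pyran-3(6H)-one F1.
- Anhydrous HBr (Et2O/CH2Cl2, −40 °C) opens it at the tertiary carbon, where the electronic and trans-diaxial preferences coincide. This gives (2R)-2-[(1S,3R,4R)-4-bromo-3-hydroxy-4-methylcyclohexyl]-2,6,6-trimethyl-2H-pyran-3(6H)-one F2.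
- SOCl2/pyridine (CH2Cl2, −20 °C) then converts the axial alcohol into a chlorosulfite. It leaves with participation of the antiperiplanar bromine, and chloride opens the same bromiranium ion at the tertiary carbon to give 13.
- The price is two more steps and the loss of the other epoxide.

**Step 4.**
- Risk: the oxocarbenium ion is destabilised by the conjugated ketone, so ionisation may be slow.
- Risk: 1,2-methylation of the ketone, loss of a proton to an exocyclic enol ether, or capture of the cation by the ring A alkene may compete.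
- The fallback moves the methylation to the allylic-alcohol oxidation level, where the cation is far better stabilised. It sets out from 9 and comes back at 10.
- MeOH/HC(OMe)3/PPTS gives the ketal (2R)-6-methoxy-2,6-dimethyl-2-[(1S)-4-methylcyclohex-3-en-1-yl]-2H-pyran-3(6H)-one F3.
- NaBH4/CeCl3·7H2O (MeOH, −78 °C) gives (2R,3S)-6-methoxy-2,6-dimethyl-2-[(1S)-4-methylcyclohex-3-en-1-yl]-3,6-dihydro-2H-pyran-3-ol F4.
- AlMe3 (4 equiv, CH2Cl2, −78 → 0 °C) replaces methoxy by methyl at the ketal carbon in the Ferrier sense. This gives (2R,3S)-2,6,6-trimethyl-2-[(1S)-4-methylcyclohex-3-en-1-yl]-3,6-dihydro-2H-pyran-3-ol F5.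
- MnO2 (CH2Cl2, rt) re-oxidises the allylic alcohol to 10.

**Step 2.**
- Risk: a furyl Grignard reagent made by way of the lithium compound (LiBr present) may give lower selectivity than aryl Grignard reagents.
- Risk: the two carbinol epimers differ only in a remote alkene and are hard to separate at this stage.
- The fallback replaces reagent-controlled addition by selection during the ring expansion. It sets out from 3 and 4 and comes back at 9.
- Compound 5 (from 4 and n-BuLi) is added to 3 in THF at −78 °C without ligand. This gives 7 together with its carbinol epimer (1S)-1-[(1S)-4-methylcyclohex-3-en-1-yl]-1-(5-methylfuran-2-yl)ethan-1-ol F6 in about 1:1 ratio.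
- The mixture is oxidised with t-BuOOH (0.55 equiv), Ti(OiPr)4 and the diisopropyl tartrate antipode for which 7 is the fast-reacting carbinol (CH2Cl2, −20 °C). This is the kinetic-resolution variant of the same ring expansion, known for 2-furylcarbinols.
- Compound 7 goes directly to 9, while F6 stays behind and is removed on silica.

## Further compounds
F1 | step 5 | (2R)-2,6,6-trimethyl-2-[(1R,3S,6S)-6-methyl-7-oxabicyclo[4.1.0]heptan-3-yl]-2H-pyran-3(6H)-one | CC1(C)C=CC(=O)[C@@](C)([C@H]2CC[C@]3(C)O[C@@H]3C2)O1
F2 | step 5 | (2R)-2-[(1S,3R,4R)-4-bromo-3-hydroxy-4-methylcyclohexyl]-2,6,6-trimethyl-2H-pyran-3(6H)-one | CC1(C)C=CC(=O)[C@@](C)([C@H]2CC[C@@](C)(Br)[C@H](O)C2)O1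
F3 | step 4 | (2R)-6-methoxy-2,6-dimethyl-2-[(1S)-4-methylcyclohex-3-en-1-yl]-2H-pyran-3(6H)-one, both anomers | COC1(C)C=CC(=O)[C@@](C)([C@H]2CCC(C)=CC2)O1
F4 | step 4 | (2R,3S)-6-methoxy-2,6-dimethyl-2-[(1S)-4-methylcyclohex-3-en-1-yl]-3,6-dihydro-2H-pyran-3-ol, both anomers | COC1(C)C=C[C@H](O)[C@@](C)([C@H]2CCC(C)=CC2)O1
F5 | step 4 | (2R,3S)-2,6,6-trimethyl-2-[(1S)-4-methylcyclohex-3-en-1-yl]-3,6-dihydro-2H-pyran-3-ol | CC1(C)C=C[C@H](O)[C@@](C)([C@H]2CCC(C)=CC2)O1
F6 | step 2 | (1S)-1-[(1S)-4-methylcyclohex-3-en-1-yl]-1-(5-methylfuran-2-yl)ethan-1-ol | Cc1ccc(o1)[C@](C)([C@H]2CCC(C)=CC2)O
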